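**Reading time.** At the reading, 20 h for south and 30 h for south-west, I want to know how many half-lives of starting material have passed, N. The fraction left is one half raised to N.

common to all: starting material 0.021 M; free catalyst 0.13 mM

| run | second substrate | partner | temperature | remark | time |
|---|---|---|---|---|---|
| ash | 0.015 M (in portions, 2) | 0.0231 M | −45 °C | run made earlier; portions every 4.0 h |  |
| birch | 0.023 M (in portions, 2) | 0.0231 M | −30 °C | run made earlier; portions every 4.0 h |  |
| cedar | 0.0105 M (in portions, 2) | 0.012 M | −45 °C | run made earlier; portions every 4.0 h |  |
| south | 0.0105 M (in portions, 2) | 0.0231 M |  | at −20 °C throughout; the portions of second substrate follow each other after 4.0 h, the first at the start | 20 h |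
| south-west | 0.0105 M (in portions, 2) | 0.0231 M |  | at −40 °C until 10 h, from then on at −20 °C; the portions of second substrate follow each other after 4.0 h, the first at the start | 30 h |

1. which of the two ends with the higher amount of target, in percent of the starting material charged ("neither" if they lie within 2 percentage points) (south / south-west / neither)
2. target at the end, in percent of the starting material charged, south
3. target at the end, in percent of the starting material charged, south-west

- ash (time / h: target / %, starting material / %): 1.33: 1, 97; 2.50: 2, 99; 5.00: 0, 101; 10.0: 1, 98; 20.0: 6, 89
- birch (time / h: target / %, starting material / %): 0.833: 4, 94; 1.50: 2, 97; 3.00: 11, 91; 6.00: 12, 85; 12.0: 26, 74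
- cedar (time / h: target / %, starting material / %): 1.50: 3, 101; 5.00: 6, 95; 8.00: 0, 97; 12.0: 4, 93; 20.0: 5, 95

(each reading ± 2 percentage points)

- on the list of suspects stand: starting material + free catalyst <-> catalyst intermediate A; partner + catalyst intermediate A -> free catalyst + target; second substrate + free catalyst <-> catalyst intermediate B; partner + catalyst intermediate B -> free catalyst + second product; free catalyst + target -> free catalyst + over-reaction product

**What matters.** I read the last points as first-order loss (pseudo-first-order). Ash loses 0.00583 /h and birch 0.0251 /h, a factor of 4.31 between their temperatures. Carried on to −20 °C, this gives a half-life of 10.4 h. That number matters: off by a factor of two either way, it puts the starting material left in south at 51.4 % or 6.95 %. It rests on ash's loss of 11.0 %, read with a scatter of 2 percentage points.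

The cold hours matter little. At −40 °C the half-life comes to 73.1 h, so south-west's 10 h there count 0.137 half-lives, far fewer than its warm hours. Partner stands outside my count: its 0.0231 M exceeds the starting material but falls short of starting material plus second substrate, and I cannot read from these runs how it divides.

**My count.** For south-west N, the hours at each temperature divided by the half-life there and summed, is 2.05; for south it is 1.92. These leave 26.5 % in south and 24.1 % in south-west. That gap of 2.4 points is in starting material left, whereas the margin of 2 points is set on target, so my count gives no figure for target and does not say which flask ends higher.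

**The forecast.** It says neither, with 56 % (35 % to 78 %) for south and 57 % (35 % to 80 %) for south-west: “The two should therefore end about equal”.

**The flasks.** South ends at 59.2 % target and south-west at 58.5 %, so the answer is neither.

    starting material + free catalyst ⇌ catalyst intermediate A (K = 300 /M, k = 170 /M/h, Ea = 54.0 kJ/mol, ΔH = −5.00 kJ/mol)
    partner + catalyst intermediate A → free catalyst + target (k = 500 /M/h, Ea = 52.0 kJ/mol)
    second substrate + free catalyst ⇌ catalyst intermediate B (K = 280 /M, k = 190 /M/h, Ea = 51.0 kJ/mol, ΔH = −55.0 kJ/mol)
    partner + catalyst intermediate B → free catalyst + second product (k = 46.0 /M/h, Ea = 44.0 kJ/mol)
    free catalyst + target → free catalyst + over-reaction product (k = 42.0 /M/h, Ea = 52.0 kJ/mol)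
    (constants at −40 °C)

**Longer reading.** South-west's cold count gave 91.0 % of starting material at 10.0 h, and the flask held 90.5 %. At 30 h, N of 2.05 gave 24.1 %, but south-west held 11 % unbound, less than the count. The neighbouring flask is south-west read at 3.0 d. There N becomes 6.08, leaving 1.48 %, and that flask holds 1.0 % unbound. Its target has fallen to 17.8 %, and over-reaction product stands at 81.1 %.

The numbers in the tables are simulated from invented constants.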